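**Retrosynthetic overview**

1. The target comes from its bis(benzyl ether) by hydrogenolysis; benzyl is the only protecting group used.
2. The oxolane is the only ring made. Its C7'–O bond is closed by attack of the C7 hydroxyl on the benzylic, quinone-methide-like carbon of a 7',8'-epoxide, mirroring the presumed epoxidation and oxa-cyclisation of an 8–8'-linked 7'-ene seco-lignan.
3. The epoxide is made in the same pot by asymmetric epoxidation of an acyclic (E)-alkenol, so C7', C8' and the tertiary OH are set together.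
4. The (E)-alkenol comes from a syn-homopropargylic alcohol and an aryl bromide by one-pot methylalumination and cross-coupling.
5. The alkynol comes from O-benzylvanillin and a chiral allenylstannane (sets C7 and C8), itself made from (R)-but-3-yn-2-ol.

Assumption: (R)-but-3-yn-2-ol, O-benzylvanillin, 4-benzyloxy-3-methoxybromobenzene and the L-fructose-derived Shi ketone are taken as purchasable; lignan numbering is used (C7/C7' benzylic, C8/C8' methyl-bearing, OH on C8'; oxolane C2 = C7', C3 = C8', C4 = C8, C5 = C7), the target being (2R,3S,4S,5S)-2,5-bis(4-hydroxy-3-methoxyphenyl)-3,4-dimethyloxolan-3-ol.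

**Route**

Step 1
Reactants: 1 (R)-but-3-yn-2-ol
Product: 2 (R)-but-3-yn-2-yl methanesulfonate
Conditions: MsCl, Et3N, CH2Cl2, −78 to 0 °C
Reagents that add atoms: methanesulfonyl chloride, CS(=O)(=O)Cl
Why: Plain O-sulfonylation of a secondary propargylic alcohol (sulfonate ester formation); the C–O bond is not broken, so the (R) centre is kept.

Step 2
Reactants: 2 (R)-but-3-yn-2-yl methanesulfonate
Product: 3 (P)-tributyl(buta-1,2-dien-1-yl)stannane
Conditions: Bu3SnH, LiN(i-Pr)2, THF, 0 °C; CuBr·SMe2, −78 °C; then 2, −78 °C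
Reagents that add atoms: tributyltin hydride, CCCC[SnH](CCCC)CCCC
Why: Anti-SN2' displacement of the propargylic mesylate by the stannylcopper reagent (Marshall allenylstannane synthesis) transfers the (R) centre into the (P) allene axis.

Step 3
Reactants: 3 (P)-tributyl(buta-1,2-dien-1-yl)stannane; 4 4-(benzyloxy)-3-methoxybenzaldehyde (O-benzylvanillin)
Product: 5 (1S,2R)-1-[4-(benzyloxy)-3-methoxyphenyl]-2-methylbut-3-yn-1-ol
Conditions: BF3·OEt2 (1.5 equiv), CH2Cl2, −78 °C; aq. NaHCO3
Reagents that add atoms: none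
Why: BF3-promoted anti-SE2' addition of the chiral allenylstannane through an open antiperiplanar transition state (Marshall propargylation) fixes C2 as R from the allene axis and gives the syn adduct, hence 1S.

Step 4
Reactants: 5 (1S,2R)-1-[4-(benzyloxy)-3-methoxyphenyl]-2-methylbut-3-yn-1-ol; 6 1-(benzyloxy)-4-bromo-2-methoxybenzene
Product: 8 (1S,2R,3E)-1,4-bis[4-(benzyloxy)-3-methoxyphenyl]-2,3-dimethylbut-3-en-1-ol, via (E)-alkenyldimethylalane 7 (not isolated)
Conditions: AlMe3 (3 equiv), Cp2ZrCl2 (0.5 equiv), CH2Cl2, 0 °C to rt; evaporate; then 6, ZnCl2 (0.3 equiv), Pd(P(t-Bu)3)2 (3 mol %), THF, 45 °C; aq. KNaC4H4O6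
Reagents that add atoms: trimethylaluminium, C[Al](C)C
Why: Negishi zirconium-catalysed syn-methylalumination puts CH3 on the internal and Al on the terminal alkyne carbon, and the Pd/Zn Negishi cross-coupling with 6 goes with retention, so only the E trisubstituted styrene forms and no stereocentre is touched.

Step 5
Reactants: 8 (1S,2R,3E)-1,4-bis[4-(benzyloxy)-3-methoxyphenyl]-2,3-dimethylbut-3-en-1-ol
Product: 10 (2R,3S,4S,5S)-2,5-bis[4-(benzyloxy)-3-methoxyphenyl]-3,4-dimethyloxolan-3-ol, via (2S,3S)-epoxy alcohol 9 (not isolated)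
Conditions: L-fructose-derived Shi ketone (30 mol %), Oxone (2KHSO5·KHSO4·K2SO4), K2CO3, Bu4NHSO4, MeCN–CH2(OMe)2 / aq. Na2B4O7 buffer (pH 10.5), 0 °C; extract into CH2Cl2, then CSA (5 mol %), −20 °C
Reagents that add atoms: potassium peroxymonosulfate (active salt of Oxone), [K+].[O-]S(=O)(=O)OO
Why: Shi asymmetric epoxidation with the L-fructose ketone (the enantiomer of the D-fructose ketone that gives (R,R)-oxides from E-styrenes) sets C8' as the (2S,3S)-oxirane under reagent control, and acid-triggered 5-endo epoxide opening at the quinone-methide-like benzylic carbon by the C7 hydroxyl with inversion (as in flavan-3-ol syntheses from E-diarylpropene oxides) closes the oxolane with the C7' aryl trans to OH and cis to the C8' methyl.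

Step 6
Reactants: 10 (2R,3S,4S,5S)-2,5-bis[4-(benzyloxy)-3-methoxyphenyl]-3,4-dimethyloxolan-3-ol
Product: 11 (2R,3S,4S,5S)-2,5-bis(4-hydroxy-3-methoxyphenyl)-3,4-dimethyloxolan-3-ol (CNP0234919.3)
Conditions: H2 (1 atm), Pd/C (10 wt % Pd on carbon), EtOAc–EtOH, rt, short reaction time
Reagents that add atoms: none
Why: Catalytic hydrogenolysis of the two aryl benzyl ethers; the hindered ring benzylic C–O bonds of 2,5-diaryloxolane lignans survive brief exposure at 1 atm and no stereocentre is affected.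

**Compound list**

1 | (R)-but-3-yn-2-ol | C[C@@H](O)C#C | starting material
2 | (R)-but-3-yn-2-yl methanesulfonate | C[C@@H](OS(C)(=O)=O)C#C | intermediate
3 | (P)-tributyl(buta-1,2-dien-1-yl)stannane | [H]C([Sn](CCCC)(CCCC)CCCC)=[C@]=C([H])C | intermediate
4 | 4-(benzyloxy)-3-methoxybenzaldehyde | COc1cc(C=O)ccc1OCc1ccccc1 | starting material
5 | (1S,2R)-1-[4-(benzyloxy)-3-methoxyphenyl]-2-methylbut-3-yn-1-ol | COc1cc([C@@H](O)[C@H](C)C#C)ccc1OCc1ccccc1 | intermediate
6 | 1-(benzyloxy)-4-bromo-2-methoxybenzene | COc1cc(Br)ccc1OCc1ccccc1 | starting material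
7 | (E)-alkenyldimethylalane (dimethylaluminium alkoxide of the carbinol) | COc1cc([C@@H](O[Al](C)C)[C@H](C)/C(C)=C/[Al](C)C)ccc1OCc1ccccc1 | intermediate (not isolated)
8 | (1S,2R,3E)-1,4-bis[4-(benzyloxy)-3-methoxyphenyl]-2,3-dimethylbut-3-en-1-ol | COc1cc([C@@H](O)[C@H](C)/C(C)=C/c2ccc(OCc3ccccc3)c(OC)c2)ccc1OCc1ccccc1 | intermediate
9 | (1S,2S)-1-[4-(benzyloxy)-3-methoxyphenyl]-2-{(2S,3S)-3-[4-(benzyloxy)-3-methoxyphenyl]-2-methyloxiran-2-yl}propan-1-ol | COc1cc([C@@H](O)[C@H](C)[C@]2(C)O[C@H]2c3ccc(OCc4ccccc4)c(OC)c3)ccc1OCc1ccccc1 | intermediate (not isolated)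
10 | (2R,3S,4S,5S)-2,5-bis[4-(benzyloxy)-3-methoxyphenyl]-3,4-dimethyloxolan-3-ol | COc1cc([C@H]2O[C@H](c3ccc(OCc4ccccc4)c(OC)c3)[C@@](C)(O)[C@H]2C)ccc1OCc1ccccc1 | intermediate
11 | (2R,3S,4S,5S)-2,5-bis(4-hydroxy-3-methoxyphenyl)-3,4-dimethyloxolan-3-ol | COc1cc([C@H]2O[C@H](c3ccc(O)c(OC)c3)[C@@](C)(O)[C@H]2C)ccc1O | target

**Totals**

Total step count: 6. Longest linear sequence: 6 steps (1 → 2 → 3 → 5 → 8 → 10 → 11).

**Three steps most likely to fail**

Step 5 is the most exposed. The benzylic epoxide carbon carries an electron-rich 4-benzyloxy-3-methoxyphenyl group, so the opening can drift from SN2-like to a free benzylic cation. A free cation would give the C7' epimer (aryl cis to OH), Friedel–Crafts closure onto the other ring, or a 1,2-shift to a ketone. The epoxidation face may also be mismatched with the C8 centre. The fallback sets out from 5 and comes back at 11. It makes the C7' aryl electron-poor so that the oxirane behaves like a plain phenyloxirane. 4-Bromo-2-methoxyphenol is acylated (t-BuCOCl, Et3N, CH2Cl2) to 4-bromo-2-methoxyphenyl pivalate F1. F1 is coupled with 5 by the methylalumination and cross-coupling of step 4 (excess AlMe3 removed before the palladium stage) to give the pivalate alkenol F2. The same Shi epoxidation gives the now isolable pivalate epoxide F3. CSA or BF3·OEt2 in CH2Cl2 at low temperature closes F3 with clean inversion to the oxolane pivalate F4. K2CO3 in MeOH removes the ester to give the monobenzyl oxolane phenol F5, and hydrogenolysis as in step 6 gives 11.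

Step 4 is next. AlMe3 may ionise or methylate the electron-rich benzylic aluminium alkoxide, the alkenylalane may isomerise by chelation if warmed, and leftover Al–CH3 can methylate the aryl bromide in the palladium stage. The fallback sets out from 5 and comes back at 8. It separates the two events. Carboalumination is run cold (AlMe3, Cp2ZrCl2, 1 equiv H2O, −20 °C) and quenched with I2 to give the (E)-vinyl iodide F6. Suzuki–Miyaura coupling of F6 with purchasable [4-(benzyloxy)-3-methoxyphenyl]boronic acid (PdCl2(dppf), K3PO4, THF–H2O, 50 °C) then gives 8 with no aluminium present.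

Step 3 is third. The open transition state may give a modest syn/anti ratio with an electron-rich aromatic aldehyde, and the p-alkoxybenzylic alkoxide is acid-sensitive in the presence of BF3. The fallback sets out from 4 and comes back at 8, bypassing 5. It uses a closed transition state for the syn relationship. Pd(PPh3)4-catalysed 1,4-hydrosilylation of isoprene with HSiCl3 gives (Z)-trichloro(2-methylbut-2-en-1-yl)silane F7. Addition of F7 to 4 under Denmark's chiral bisphosphoramide catalysis (i-Pr2NEt, CH2Cl2, −78 °C; Z geometry gives syn) gives the (1S,2R)-homoallylic alcohol F8. Heck arylation of F8 with 6 (Pd(OAc)2, P(o-tol)3, Et3N, DMF, 90 °C) gives 8 through benzylic β-hydride elimination; double-bond isomers are removed by chromatography.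

**Further compounds**

F1 | step 5 | 4-bromo-2-methoxyphenyl pivalate | COc1cc(Br)ccc1OC(=O)C(C)(C)C
F2 | step 5 | 4-[(1E,3R,4S)-4-(4-(benzyloxy)-3-methoxyphenyl)-4-hydroxy-2,3-dimethylbut-1-en-1-yl]-2-methoxyphenyl pivalate | COc1cc([C@@H](O)[C@H](C)/C(C)=C/c2ccc(OC(=O)C(C)(C)C)c(OC)c2)ccc1OCc1ccccc1
F3 | step 5 | 4-{(2S,3S)-3-[(1S,2S)-1-(4-(benzyloxy)-3-methoxyphenyl)-1-hydroxypropan-2-yl]-3-methyloxiran-2-yl}-2-methoxyphenyl pivalate | COc1cc([C@@H](O)[C@H](C)[C@]2(C)O[C@H]2c3ccc(OC(=O)C(C)(C)C)c(OC)c3)ccc1OCc1ccccc1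
F4 | step 5 | 4-[(2R,3S,4S,5S)-5-(4-(benzyloxy)-3-methoxyphenyl)-3-hydroxy-3,4-dimethyloxolan-2-yl]-2-methoxyphenyl pivalate | COc1cc([C@H]2O[C@H](c3ccc(OC(=O)C(C)(C)C)c(OC)c3)[C@@](C)(O)[C@H]2C)ccc1OCc1ccccc1
F5 | step 5 | (2R,3S,4S,5S)-5-[4-(benzyloxy)-3-methoxyphenyl]-2-(4-hydroxy-3-methoxyphenyl)-3,4-dimethyloxolan-3-ol | COc1cc([C@H]2O[C@H](c3ccc(O)c(OC)c3)[C@@](C)(O)[C@H]2C)ccc1OCc1ccccc1
F6 | step 4 | (1S,2R,3E)-1-[4-(benzyloxy)-3-methoxyphenyl]-4-iodo-2,3-dimethylbut-3-en-1-ol | COc1cc([C@@H](O)[C@H](C)/C(C)=C/I)ccc1OCc1ccccc1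
F7 | step 3 | (Z)-trichloro(2-methylbut-2-en-1-yl)silane | C/C=C(/C)C[Si](Cl)(Cl)Cl
F8 | step 3 | (1S,2R)-1-[4-(benzyloxy)-3-methoxyphenyl]-2,3-dimethylbut-3-en-1-ol | COc1cc([C@@H](O)[C@H](C)C(C)=C)ccc1OCc1ccccc1
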